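Its constants were set for the occasion; the rest is arithmetic.

I decide to reckon from the rate at which the solid reagent feeds the partner, and to ask afterwards whether the size of the solid charge matters.

    starting material + partner ⇌ target (K1 = 70 L mol⁻¹, k1 = 190 L mol⁻¹ s⁻¹)
    second substrate + partner → second product (k2 = 140 L mol⁻¹ s⁻¹)
    solid reagent ⇌ partner, rate k3*(cs3 - [partner]) while solid is left; crystals form when [partner] > cs3 (cs3 = 9.0 mM, k3 = 0.058 s⁻¹)
    target → over-reaction product (k4 = 0.083 s⁻¹)

common to all: starting material 10 mM; second substrate 20.0 mM; time 8.0 s
- midnight: solid reagent 6.00 mM
- noon: solid reagent 12.0 mM
- spring: solid reagent 24.0 mM

- given per volume of solution although it is solid: solid reagent
- at the start none of the solid reagent is in solution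
- run time (midnight): 8.0 s

- which of these there is most of at the end, counted by the starting material in it, midnight (target / starting material / over-reaction product)
- which of these there is most of at the end, counted by the starting material in it, noon (target / starting material / over-reaction product)
- which of these there is most of at the end, counted by the starting material in it, spring (target / starting material / over-reaction product)
- the largest of these amounts at the end, in percent of the starting material charged, midnight
- the largest of these amounts at the end, in percent of the starting material charged, noon
- the largest of these amounts at the end, in percent of the starting material charged, spring

The solid reagent dissolves into the solution as partner. The second substrate removes partner for good, while the starting material binds it reversibly as target, and the target slowly turns into over-reaction product. I take the feed as steady at 0.522 mM s⁻¹, because I reckon the partner to stay near 0.186 mM, far below its solubility. That is the partner's slope at the start, or 0.0522 s⁻¹ as a fraction of the starting material charged. At this feed the smallest charge lasts 11.5 s, and every charge outlasts the run, so I expect the same curve in the three flasks.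

The second substrate is in excess of what the feed brings in the run and takes up partner in a pseudo-first-order way at 2.80 s⁻¹. Target returns its partner much faster than it goes on to over-reaction product, so binding stays near equilibrium. Partner and target then form one pool of 1.70 times the free partner, and this pool reaches its level at a knee near 0.607 s, well inside the run.

At that level the feed equals the scavenging, and the fraction of the charge standing as target is 1.31%. This fraction, the equilibrium constant times the feed over the scavenging rate, I call the held share.

Past the knee, over-reaction product climbs at the rate constant of its step times the held share, and I reckon it at 0.801% by the end. That leaves 97.9% as starting material. But the flat level carries an error: by this reckoning the second substrate gives up 20.9% of its charge by the end. The level therefore creeps up to 1.65%, and over-reaction product to 0.894%. This second estimate gives 97.5%, so I commit to starting material between these two figures in each flask.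

The forecast names starting material with 97.7%, range 96.5% to 98.5%, for each flask, saying that “all three runs should come out essentially identical”.

The flask gives starting material at 97.8% at midnight, starting material at 97.8% at noon and starting material at 97.8% in spring. The midnight flask, with the smallest charge, holds 31.8% of its solid reagent at 8.00 s. Its target reads 1.41%, a little above the held share of 1.31%. For a neighbour of the noon flask, charged with 5.0 mM of second substrate, the held share becomes 5.22%, and that neighbour reads 5.26% of target at 8.00 s.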